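**Small charge.** A small charge of partner B, 0.80 equiv on Thursday, left the substrate at 71.9% after 6.00 h, so 35.1% of that partner B reached substrate. I took the rest to have been lost one for one with partner A, so that substrate and partner A compete for partner B.

| flask | substrate | partner A | partner B | remark | time |
|---|---|---|---|---|---|
| Thursday's | 0.50 M (in portions, 4) | 1 equiv | 0.80 equiv | run made earlier; portions every 8.0 min |  |
| Saturday's | 0.50 M (in portions, 4) | 1 equiv | 1.8 equiv | run made earlier; portions every 8.0 min |  |
| Monday's | 0.25 M (in portions, 4) | 1 equiv | 1.2 equiv | run made earlier; portions every 8.0 min |  |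
| flask | 0.50 M (in portions, 4) | 1.00 equiv | 1.20 equiv | the portions of substrate follow each other after 8.0 min, the first at the start | 5.0 h |

| run | time / h | target / % | substrate / % | open intermediate / % |
|---|---|---|---|---|
| Thursday's | 0.417 | 2.9 | 87.7 | 8.9 |
| Thursday's | 1.33 | 17.7 | 74.6 | 8.2 |
| Thursday's | 2.00 | 21.6 | 73.2 | 5.7 |
| Thursday's | 3.00 | 25.2 | 71.8 | 3.1 |
| Thursday's | 5.00 | 26.1 | 72.1 | 1.5 |
| Thursday's | 6.00 | 26.9 | 71.9 | 0.7 |
| Saturday's | 1.00 | 34.3 | 46.4 | 18.9 |
| Saturday's | 2.00 | 53.2 | 31.3 | 16.2 |
| Saturday's | 3.00 | 59.7 | 25.5 | 14.7 |
| Saturday's | 4.00 | 63.3 | 22.6 | 13.7 |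
| Saturday's | 5.00 | 65.9 | 20.4 | 13.9 |
| Saturday's | 6.00 | 66.8 | 19.2 | 13.8 |
| Monday's | 0.500 | 2.3 | 85.1 | 12.5 |
| Monday's | 0.833 | 7.4 | 75.0 | 17.4 |
| Monday's | 1.50 | 18.8 | 65.0 | 16.5 |
| Monday's | 3.00 | 33.0 | 55.4 | 11.3 |
| Monday's | 6.00 | 42.8 | 51.3 | 6.2 |

(standard deviation of a reading: 0.3 percentage points)

- a reading or a percentage of target counts all its forms, free or not
- the concentration of target that is asked is that of its free form alone

* concentration of target (only what is free in solution) at 5.0 h, in M
* concentration of substrate at 5.0 h, in M
* concentration of open intermediate at 5.0 h, in M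
* concentration of partner A at 5.0 h, in M

**Fastest rung.** In each flask the portions are in by 0.400 h.

**Middle rung.** Thursday's substrate moved by 1.3 percentage points between 2.00 h and 6.00 h, and Monday's by 4.1 points between 3.00 h and 6.00 h. I read this as the contest for partner B closing, in those two runs, within the hours read.

**Slowest rung.** Thursday's open intermediate then fell from 8.2% at 1.33 h to 0.7% at 6.00 h. I took this drain to change what the substrate has become, but not how much substrate is left, so I reckoned the contest apart.

**Contest rule.** Let a and d be the fractions of substrate and partner A left. Taking partner B as gone, with one equivalent of partner A, the balance gives d = 2 − a − (equivalents of partner B). Thursday's ln d / ln a is 2.22 and Monday's is 1.87, with mean 2.04. This apparent selectivity factor S, for substrate given in portions at this spacing, the logarithm of the fraction of partner A left over that of the substrate left, I rounded to 2, so d = a². For the flask, a = 52.5%. My reckoning is thus 0.262 M substrate, 0.138 M partner A, and 0.238 M of target and open intermediate together.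

**The forecast.** The forecast gave 0.19 M free target, 0.26 M substrate, 0.03 M open intermediate and 0.05 M partner A, reasoning that “both partners are nearly spent”. Its partner A is less than mine.

**The result.** The flask gave 0.218 M free target, 0.267 M substrate, 0.0152 M open intermediate and 0.134 M partner A.

    substrate + partner B → open intermediate (k = 7.15 × 10⁻⁴ /M/s)
    partner B + partner A → second intermediate (k = 0.00108 /M/s)
    open intermediate + second intermediate → target (k = 0.00337 /M/s)
    2 second intermediate → homo product (k = 4.29 × 10⁻⁴ /M/s)
    crystals ⇌ target, rate k5*(cs5 - [target]) while solid is left; crystals form when [target] > cs5 (solubility = 0.220 M, k = 0.0612 /s)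

**The contest.** In the flask at 5.0 h, partner B, the limiting reagent, stood at 0.11% of its charge, less than partner A at 27% and substrate at 53%. Those two remainders give S = 2.10, where Thursday's and Monday's readings gave 2.04. With 0.600 equiv of partner A, d = a² and the balance rewritten for that charge give 33.3% of the substrate left, and that flask held 34.1%.

The runs were generated by integration for an exercise; scatter was added.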